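**Plan** (chroman numbering; ring A = benzene ring, ring B = dihydropyran ring)

1. The target is the 5-formyl derivative of (R)-δ-tocotrienol: one stereocentre (C2, R) and two E trisubstituted alkenes in the side chain.
2. Retrosynthesis: unmask CHO (from an N-tert-butyl imine) and OH (from a MOM ether), then open ring B by cutting C3–C4 and O1–C8a together. This gives an aryl piece (C4 as a methyl group, C8a as C–Br) and the (R)-epoxide O1–C2–C3, which already carries C2, its methyl group and the whole side chain; the epoxide goes back to farnesylacetone and (2E,6E)-farnesyl bromide.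
3. Enabling feature: on ring A, C4 is a benzylic carbon on C4a directly ortho to the C5 formyl carbon (as the imine it makes C4–H acidic and holds the base). C8a, which must bind O1, lies para to the C6 oxygen between C4a and the methyl-bearing C8, which is exactly the brominated carbon of 4-bromo-3,5-dimethylphenol. A 2,2-disubstituted epoxide offers C3 as electrophile and frees O1 as nucleophile.
4. Forward order: ortho-formylation of the symmetric phenol (this makes the two methyl groups different), MOM ether, imine; in parallel farnesyl bromide to methyl ketone to epoxide; the pieces are joined and ring B is closed last in one flask (C3–C4, then O1–C8a); acid then frees CHO and OH.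
5. Stereochemistry: C2 is set by catalyst-controlled methylene transfer to the methyl ketone (step 5) and is not touched again, since the annulation makes bonds only at C3 and O1; the alkene geometry comes with farnesyl bromide.

Key step: step 6

Assumption: in step 5 the (R)-binaphthoxide complex is written as the antipode that gives the (R)-epoxide; the sense of induction for this dialkyl ketone is to be checked on the first run, and the (S)-binaphthoxide complex is used if it proves opposite.

**Step 1**
Reactants: 1 4-bromo-3,5-dimethylphenol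
Product: 2 3-bromo-6-hydroxy-2,4-dimethylbenzaldehyde
Conditions: MgCl2, Et3N, (CH2O)n, MeCN, reflux; aq. HCl work-up
Reagents that add atoms: paraformaldehyde (as formaldehyde), C=O
Why: Magnesium-phenoxide-directed ortho-formylation (Casnati–Skattebøl reaction) places the formyl group only ortho to the OH, and since the two ortho positions of 1 are mirror-related a single aldehyde should form in which the methyl group next to CHO (the future C4) is now distinct from the other one (the future C8 methyl).

**Step 2**
Reactants: 2 3-bromo-6-hydroxy-2,4-dimethylbenzaldehyde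
Product: 3 3-bromo-6-(methoxymethoxy)-2,4-dimethylbenzaldehyde
Conditions: MOMCl, iPr2NEt, CH2Cl2, 0 → 23 °C
Reagents that add atoms: chloromethyl methyl ether, COCCl
Why: O-alkylation of the phenol with an alpha-chloro ether (MOM protection, Williamson type) masks the acidic OH as an acetal that withstands amide bases, alkoxides and the palladium step.

**Step 3**
Reactants: 3 3-bromo-6-(methoxymethoxy)-2,4-dimethylbenzaldehyde
Product: 4 (E)-1-[3-bromo-6-(methoxymethoxy)-2,4-dimethylphenyl]-N-tert-butylmethanimine
Conditions: t-BuNH2 (excess), 4 Å molecular sieves, CH2Cl2, 40 °C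
Reagents that add atoms: tert-butylamine, CC(C)(C)N
Why: Condensation of the aldehyde with a primary amine (imine formation) should give the E aldimine, which shields the formyl carbon from nucleophiles and, having no alpha hydrogen on the nitrogen substituent, serves as directing and anion-stabilising group for lateral lithiation.

**Step 4**
Reactants: 5 (2E,6E)-farnesyl bromide; 6 ethyl acetoacetate
Product: 8 (5E,9E)-6,10,14-trimethylpentadeca-5,9,13-trien-2-one (farnesylacetone), via beta-keto ester 7 (not isolated)
Conditions: NaOEt, EtOH, 0 → 23 °C; then aq. NaOH, 50 °C; then aq. HCl to pH 3, 50 °C (−CO2)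
Reagents that add atoms: none
Why: Acetoacetic ester synthesis: SN2 alkylation of the acetoacetate enolate at the primary allylic bromide (olefin geometry untouched), then saponification and decarboxylation of the beta-keto acid, should give the methyl ketone.

**Step 5**
Reactants: 8 (5E,9E)-6,10,14-trimethylpentadeca-5,9,13-trien-2-one
Product: 9 (2R)-2-methyl-2-[(3E,7E)-4,8,12-trimethyltrideca-3,7,11-trien-1-yl]oxirane
Conditions: Me2S(O)=CH2 (from Me3S(O)I, NaH, THF), LaLi3[(R)-binaphthoxide]3 (5 mol %), (2,4,6-(MeO)3C6H2)3P=O (5 mol %), 5 Å molecular sieves, THF, 23 °C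
Reagents that add atoms: dimethylsulfoxonium methylide, C[S+](C)(=O)[CH2-] (generated from trimethylsulfoxonium iodide, C[S+](C)(C)=O.[I-], and NaH)
Why: Catalytic asymmetric Corey–Chaykovsky epoxidation, in which the chiral lanthanum–lithium binaphthoxide complex binds ketone and ylide and directs methylene transfer to one carbonyl face, sets C2 (R) by catalyst control, while the isolated trisubstituted alkenes are inert to the sulfoxonium ylide.

**Step 6**
Reactants: 4 (E)-1-[3-bromo-6-(methoxymethoxy)-2,4-dimethylphenyl]-N-tert-butylmethanimine; 9 (2R)-2-methyl-2-[(3E,7E)-4,8,12-trimethyltrideca-3,7,11-trien-1-yl]oxirane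
Product: 12 (E)-N-tert-butyl-1-{(2R)-6-(methoxymethoxy)-2,8-dimethyl-2-[(3E,7E)-4,8,12-trimethyltrideca-3,7,11-trien-1-yl]-3,4-dihydro-2H-chromen-5-yl}methanimine, via benzylic lithium species 10 (not isolated), via lithium alkoxide 11 (not isolated)
Conditions: LiTMP (from 2,2,6,6-tetramethylpiperidine, n-BuLi), THF, −78 → −40 °C; 9, DMPU, −40 → 23 °C; then Pd2(dba)3 (2.5 mol %), tBuXPhos (6 mol %), toluene, 80 °C
Reagents that add atoms: none
Why: Proposed new method: a one-flask formal [3+3] annulation that merges two known reaction types, lateral lithiation–alkylation of an ortho-methyl aryl aldimine and palladium-catalysed intramolecular aryl etherification of a tertiary alkoxide (the closest precedents, each known separately; their merger with the lithium alkoxide used directly is new). Mechanism: LiTMP, held by the imine nitrogen, removes a proton from the methyl group ortho to the imine to give the delocalised benzylic anion 10, whose carbon opens epoxide 9 by SN2 attack at the unsubstituted CH2 (C3–C4 bond) and so releases the tertiary alkoxide 11; zerovalent palladium then inserts into the C8a–Br bond, bromide is exchanged for the tethered alkoxide, and C–O reductive elimination forms the O1–C8a bond. Ring B (O1, C2, C3, C4, C4a, C8a) is closed in this second event, a six-membered ring closure by reductive elimination from a seven-membered aryl(alkoxo)palladium chelate; ring A is present from the start. No stereocentre is formed: C2 comes from 9 and keeps its R configuration because the nucleophile attacks C3 and the C2–O1 bond is never broken. The selectivities needed are ortho- rather than para-methyl deprotonation (coordination of the lithium amide to the imine nitrogen), survival of the aryl bromide (amide base instead of alkyllithium and no hydrogen ortho to bromine, so neither exchange nor aryne formation), attack at the less hindered epoxide carbon, and etherification rather than reduction (neither the tertiary alkoxide nor tetramethylpiperidine has a hydrogen that palladium could remove by beta-hydride elimination).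

**Step 7**
Reactants: 12 (E)-N-tert-butyl-1-{(2R)-6-(methoxymethoxy)-2,8-dimethyl-2-[(3E,7E)-4,8,12-trimethyltrideca-3,7,11-trien-1-yl]-3,4-dihydro-2H-chromen-5-yl}methanimine
Product: 13 (2R)-6-hydroxy-2,8-dimethyl-2-[(3E,7E)-4,8,12-trimethyltrideca-3,7,11-trien-1-yl]-3,4-dihydro-2H-chromene-5-carbaldehyde
Conditions: 2 M aq. HCl, THF–MeOH, 23 → 40 °C
Reagents that add atoms: water, O
Why: Acid hydrolysis of the aldimine and acid cleavage of the MOM acetal (eased by the ortho formyl group) should occur together, while dilute acid at moderate temperature should leave the trisubstituted alkenes and the chroman ether untouched.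

**Compound list**

1 | 4-bromo-3,5-dimethylphenol | Cc1cc(O)cc(C)c1Br | starting material
2 | 3-bromo-6-hydroxy-2,4-dimethylbenzaldehyde | O=Cc1c(O)cc(C)c(Br)c1C | intermediate
3 | 3-bromo-6-(methoxymethoxy)-2,4-dimethylbenzaldehyde | O=Cc1c(OCOC)cc(C)c(Br)c1C | intermediate
4 | (E)-1-[3-bromo-6-(methoxymethoxy)-2,4-dimethylphenyl]-N-tert-butylmethanimine | CC(C)(C)/N=C/c1c(OCOC)cc(C)c(Br)c1C | intermediate
5 | (2E,6E)-1-bromo-3,7,11-trimethyldodeca-2,6,10-triene (farnesyl bromide) | CC(C)=CCC/C(C)=C/CC/C(C)=C/CBr | starting material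
6 | ethyl acetoacetate | CCOC(=O)CC(C)=O | starting material
7 | ethyl (4E,8E)-2-acetyl-5,9,13-trimethyltetradeca-4,8,12-trienoate (not isolated) | CC(C)=CCC/C(C)=C/CC/C(C)=C/CC(C(C)=O)C(=O)OCC | intermediate
8 | (5E,9E)-6,10,14-trimethylpentadeca-5,9,13-trien-2-one | CC(C)=CCC/C(C)=C/CC/C(C)=C/CCC(C)=O | intermediate
9 | (2R)-2-methyl-2-[(3E,7E)-4,8,12-trimethyltrideca-3,7,11-trien-1-yl]oxirane | CC(C)=CCC/C(C)=C/CC/C(C)=C/CC[C@]1(C)CO1 | intermediate
10 | {[2-bromo-6-[(E)-(tert-butylimino)methyl]-5-(methoxymethoxy)-3-methylphenyl]methyl}lithium (not isolated) | [Li]Cc1c(Br)c(C)cc(OCOC)c1/C=N/C(C)(C)C | intermediate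
11 | lithium (3R,6E,10E)-1-{2-bromo-6-[(E)-(tert-butylimino)methyl]-5-(methoxymethoxy)-3-methylphenyl}-3,7,11,15-tetramethylhexadeca-6,10,14-trien-3-olate (not isolated) | CC(C)=CCC/C(C)=C/CC/C(C)=C/CC[C@](O[Li])(C)CCc1c(Br)c(C)cc(OCOC)c1/C=N/C(C)(C)C | intermediate
12 | (E)-N-tert-butyl-1-{(2R)-6-(methoxymethoxy)-2,8-dimethyl-2-[(3E,7E)-4,8,12-trimethyltrideca-3,7,11-trien-1-yl]-3,4-dihydro-2H-chromen-5-yl}methanimine | CC(C)=CCC/C(C)=C/CC/C(C)=C/CC[C@]1(C)CCc2c(/C=N/C(C)(C)C)c(OCOC)cc(C)c2O1 | intermediate
13 | (2R)-6-hydroxy-2,8-dimethyl-2-[(3E,7E)-4,8,12-trimethyltrideca-3,7,11-trien-1-yl]-3,4-dihydro-2H-chromene-5-carbaldehyde | CC(C)=CCC/C(C)=C/CC/C(C)=C/CC[C@]1(C)CCc2c(C=O)c(O)cc(C)c2O1 | target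

**Step count**

Total: 7 steps. Longest linear sequence: 5 steps (steps 1, 2, 3, 6, 7); the side-chain branch is steps 4 and 5.

**Steps most likely to fail**

Step 6 (one-flask annulation). The palladium cycle may be shut down by the amine, the lithium salts or traces of unreacted base, or the epoxide opening may still be incomplete when the catalyst is added, so that the sequence stalls at the open-chain stage. Fallback, setting out from 4 and 9: the two bonds are made in two separate, individually precedented operations. Lateral lithiation of 4 (via 10) and opening of 9 are run alone, and the alkoxide 11 is quenched with aqueous NH4Cl to give, after chromatography, the bromo alcohol (3R,6E,10E)-1-{2-bromo-6-[(E)-(tert-butylimino)methyl]-5-(methoxymethoxy)-3-methylphenyl}-3,7,11,15-tetramethylhexadeca-6,10,14-trien-3-ol F1. Its ring is then closed by a copper-catalysed intramolecular Ullmann etherification (CuI, 1,10-phenanthroline, Cs2CO3, toluene, 110 °C), which returns to the route at 12.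

Step 5 (asymmetric methylene transfer). Facial discrimination between the methyl group and the unbranched CH2 chain of a purely aliphatic ketone may be insufficient, or the three alkenes may slow the catalyst, which would lower the enantiomeric purity that every later compound inherits. Fallback, setting out from 5: a tartrate-controlled sequence. The dilithio derivative of 2-methylprop-2-en-1-ol F2 (n-BuLi, TMEDA, Et2O–hexane) is alkylated by 5 to give (5E,9E)-6,10,14-trimethyl-2-methylidenepentadeca-5,9,13-trien-1-ol F3. Sharpless asymmetric epoxidation (Ti(OiPr)4, D-(−)-diethyl tartrate, t-BuOOH, 4 Å molecular sieves, CH2Cl2, −20 °C; the antipode of the tartrate that turns 2-methylprop-2-en-1-ol into (S)-2-methylglycidol) should give {(2R)-2-[(3E,7E)-4,8,12-trimethyltrideca-3,7,11-trien-1-yl]oxiran-2-yl}methanol F4. LiAlH4 (THF, 0 °C) opens the epoxide at its CH2 carbon to (2R,5E,9E)-2,6,10,14-tetramethylpentadeca-5,9,13-triene-1,2-diol F5. Tosylation of the primary hydroxyl (TsCl, pyridine, 0 °C) gives (2R,5E,9E)-2-hydroxy-2,6,10,14-tetramethylpentadeca-5,9,13-trien-1-yl 4-methylbenzenesulfonate F6, and K2CO3 in MeOH closes the ring to 9, where the route is rejoined.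

Step 7 (acidic unmasking). Protonation of the trisubstituted alkenes (hydration, chloride addition or cation–olefin cyclisation along the chain) or hydroxymethylation of the freed electron-rich phenol by released formaldehyde may compete with acetal cleavage. Fallback, setting out from 2: the phenol is carried as a fluoride-labile SEM ether so that no strong acid is needed at the end. SEMCl and iPr2NEt give 3-bromo-2,4-dimethyl-6-{[2-(trimethylsilyl)ethoxy]methoxy}benzaldehyde F7, and t-BuNH2 gives (E)-1-(3-bromo-2,4-dimethyl-6-{[2-(trimethylsilyl)ethoxy]methoxy}phenyl)-N-tert-butylmethanimine F8. The annulation of step 6 with 9 proceeds via {[2-bromo-6-[(E)-(tert-butylimino)methyl]-3-methyl-5-{[2-(trimethylsilyl)ethoxy]methoxy}phenyl]methyl}lithium F9 and lithium (3R,6E,10E)-1-{2-bromo-6-[(E)-(tert-butylimino)methyl]-3-methyl-5-{[2-(trimethylsilyl)ethoxy]methoxy}phenyl}-3,7,11,15-tetramethylhexadeca-6,10,14-trien-3-olate F10 to (E)-N-tert-butyl-1-{(2R)-2,8-dimethyl-2-[(3E,7E)-4,8,12-trimethyltrideca-3,7,11-trien-1-yl]-6-{[2-(trimethylsilyl)ethoxy]methoxy}-3,4-dihydro-2H-chromen-5-yl}methanimine F11. Brief treatment with aqueous oxalic acid on silica gel hydrolyses only the imine to (2R)-2,8-dimethyl-2-[(3E,7E)-4,8,12-trimethyltrideca-3,7,11-trien-1-yl]-6-{[2-(trimethylsilyl)ethoxy]methoxy}-3,4-dihydro-2H-chromene-5-carbaldehyde F12, and TBAF in DMPU at 60 °C removes the SEM group to give 13.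

**Further compounds**

F1 | step 6 | (3R,6E,10E)-1-{2-bromo-6-[(E)-(tert-butylimino)methyl]-5-(methoxymethoxy)-3-methylphenyl}-3,7,11,15-tetramethylhexadeca-6,10,14-trien-3-ol | CC(C)=CCC/C(C)=C/CC/C(C)=C/CC[C@](O)(C)CCc1c(Br)c(C)cc(OCOC)c1/C=N/C(C)(C)C
F2 | step 5 | dilithio derivative of 2-methylprop-2-en-1-ol | [Li]CC(=C)CO[Li]
F3 | step 5 | (5E,9E)-6,10,14-trimethyl-2-methylidenepentadeca-5,9,13-trien-1-ol | CC(C)=CCC/C(C)=C/CC/C(C)=C/CCC(=C)CO
F4 | step 5 | {(2R)-2-[(3E,7E)-4,8,12-trimethyltrideca-3,7,11-trien-1-yl]oxiran-2-yl}methanol | CC(C)=CCC/C(C)=C/CC/C(C)=C/CC[C@@]1(CO)CO1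
F5 | step 5 | (2R,5E,9E)-2,6,10,14-tetramethylpentadeca-5,9,13-triene-1,2-diol | CC(C)=CCC/C(C)=C/CC/C(C)=C/CC[C@](O)(C)CO
F6 | step 5 | (2R,5E,9E)-2-hydroxy-2,6,10,14-tetramethylpentadeca-5,9,13-trien-1-yl 4-methylbenzenesulfonate | CC(C)=CCC/C(C)=C/CC/C(C)=C/CC[C@](O)(C)COS(=O)(=O)c1ccc(C)cc1
F7 | step 7 | 3-bromo-2,4-dimethyl-6-{[2-(trimethylsilyl)ethoxy]methoxy}benzaldehyde | O=Cc1c(OCOCC[Si](C)(C)C)cc(C)c(Br)c1C
F8 | step 7 | (E)-1-(3-bromo-2,4-dimethyl-6-{[2-(trimethylsilyl)ethoxy]methoxy}phenyl)-N-tert-butylmethanimine | CC(C)(C)/N=C/c1c(OCOCC[Si](C)(C)C)cc(C)c(Br)c1C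
F9 | step 7 | {[2-bromo-6-[(E)-(tert-butylimino)methyl]-3-methyl-5-{[2-(trimethylsilyl)ethoxy]methoxy}phenyl]methyl}lithium | [Li]Cc1c(Br)c(C)cc(OCOCC[Si](C)(C)C)c1/C=N/C(C)(C)C
F10 | step 7 | lithium (3R,6E,10E)-1-{2-bromo-6-[(E)-(tert-butylimino)methyl]-3-methyl-5-{[2-(trimethylsilyl)ethoxy]methoxy}phenyl}-3,7,11,15-tetramethylhexadeca-6,10,14-trien-3-olate | CC(C)=CCC/C(C)=C/CC/C(C)=C/CC[C@](O[Li])(C)CCc1c(Br)c(C)cc(OCOCC[Si](C)(C)C)c1/C=N/C(C)(C)C
F11 | step 7 | (E)-N-tert-butyl-1-{(2R)-2,8-dimethyl-2-[(3E,7E)-4,8,12-trimethyltrideca-3,7,11-trien-1-yl]-6-{[2-(trimethylsilyl)ethoxy]methoxy}-3,4-dihydro-2H-chromen-5-yl}methanimine | CC(C)=CCC/C(C)=C/CC/C(C)=C/CC[C@]1(C)CCc2c(/C=N/C(C)(C)C)c(OCOCC[Si](C)(C)C)cc(C)c2O1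
F12 | step 7 | (2R)-2,8-dimethyl-2-[(3E,7E)-4,8,12-trimethyltrideca-3,7,11-trien-1-yl]-6-{[2-(trimethylsilyl)ethoxy]methoxy}-3,4-dihydro-2H-chromene-5-carbaldehyde | CC(C)=CCC/C(C)=C/CC/C(C)=C/CC[C@]1(C)CCc2c(C=O)c(OCOCC[Si](C)(C)C)cc(C)c2O1
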